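The route rests on detaching ring A of the flavone half at two neighbouring bonds, O1–C8a and C4–C4a. That ring bears O1 on C8a, the C4 carbonyl on C4a and oxygen on C5 and C7. This is the pattern that results when a carboxylate adds to 3,5-bis(benzyloxy)benzyne meta to the 3-alkoxy group and the acyl group then moves from oxygen to the adjacent carbanion. One operation therefore makes both bonds and gives an ortho-hydroxyaryl ynone. Its precursor is a biaryl propiolic acid whose phloroglucinol ring is differentiated from the outset: benzyl on the two oxygens flanking the biaryl bond, MOM on the para oxygen, the later O1 of the (2R)-flavanone.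

Key step: step 11

Assumption: the only stereocentre in the target string is flavanone C2, and it reads as R (O1 > C1' > C3 > H). The axis between flavanone C6 and the catechol ring carries no descriptor, so rotamers or slowly interconverting atropisomers that may appear once the phloroglucinol ring loses its symmetry are carried on together.

Step 1
Reactants: 1 3,5-bis(benzyloxy)phenol
Product: 2 3,5-bis(benzyloxy)-2-bromophenol
Conditions: NBS (1.0 equiv), CH2Cl2, −78 °C to rt
Reagents that add atoms: N-bromosuccinimide, O=C1CCC(=O)N1Br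
Why: Electrophilic aromatic bromination in a non-polar solvent at low temperature should go ortho to the free hydroxyl (hydrogen-bonded delivery, smaller neighbour) and not between the two benzyloxy groups.

Step 2
Reactants: 2 3,5-bis(benzyloxy)-2-bromophenol
Product: 3 [3,5-bis(benzyloxy)-2-bromophenoxy]trimethylsilane
Conditions: (Me3Si)2NH, THF, 70 °C; concentrate
Reagents that add atoms: hexamethyldisilazane, C[Si](C)(C)N[Si](C)(C)C
Why: O-Silylation of a phenol with hexamethyldisilazane is clean, needs no work-up and places silicon where the next step can move it to carbon.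

Step 3
Reactants: 3 [3,5-bis(benzyloxy)-2-bromophenoxy]trimethylsilane
Product: 6 3,5-bis(benzyloxy)-2-(trimethylsilyl)phenyl trifluoromethanesulfonate, via aryllithium 4 (not isolated), via lithium phenolate 5 (not isolated)
Conditions: n-BuLi, THF, −100 to −78 °C; then Tf2O, −78 °C
Reagents that add atoms: trifluoromethanesulfonic anhydride, O=S(=O)(OS(=O)(=O)C(F)(F)F)C(F)(F)F
Why: Bromine–lithium exchange gives 4, a retro-Brook 1,3-shift of silicon from O to C gives 5, and O-triflation of 5 completes the ortho-silylaryl triflate.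

Step 4
Reactants: 7 phloroglucinol
Product: 8 5-(methoxymethoxy)benzene-1,3-diol
Conditions: 7 (3 equiv), MOMCl (1 equiv), K2CO3, acetone, 0 °C to rt
Reagents that add atoms: chloromethyl methyl ether, COCCl
Why: In this Williamson-type O-alkylation a threefold excess of the cheap triol makes the mono-acetal the main ether by statistics, and unreacted 7 is removed by washing with water.

Step 5
Reactants: 8 5-(methoxymethoxy)benzene-1,3-diol
Product: 9 2-iodo-5-(methoxymethoxy)benzene-1,3-diol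
Conditions: I2 (1.0 equiv), NaHCO3, THF–H2O, 0 °C
Reagents that add atoms: iodine, II
Why: Electrophilic iodination of a resorcinol monoanion in aqueous bicarbonate prefers the carbon between the two free hydroxyls, as with resorcinol itself, and the twofold symmetry of 9 makes the site easy to confirm.

Step 6
Reactants: 9 2-iodo-5-(methoxymethoxy)benzene-1,3-diol
Product: 10 1,3-bis(benzyloxy)-2-iodo-5-(methoxymethoxy)benzene
Conditions: BnBr (2.3 equiv), K2CO3, DMF, 40 °C
Reagents that add atoms: benzyl bromide, BrCc1ccccc1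
Why: Williamson etherification of both phenols fixes the protecting-group pattern (benzyl next to iodine, MOM para to it) on which the later regiochemistry of the flavanone depends.

Step 7
Reactants: 11 3,4-bis(benzyloxy)benzaldehyde
Product: 12 4,5-bis(benzyloxy)-2-bromobenzaldehyde
Conditions: Br2, NaOAc, AcOH, rt
Reagents that add atoms: bromine, BrBr
Why: Electrophilic bromination goes para to the 3-benzyloxy group and ortho to the formyl group, as in the veratraldehyde series, and acetate buffers the HBr so that the benzyl ethers persist.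

Step 8
Reactants: 10 1,3-bis(benzyloxy)-2-iodo-5-(methoxymethoxy)benzene; 12 4,5-bis(benzyloxy)-2-bromobenzaldehyde
Product: 15 4,5-bis(benzyloxy)-2-[2,6-bis(benzyloxy)-4-(methoxymethoxy)phenyl]benzaldehyde, via aryllithium 13 (not isolated), via arylzinc chloride 14 (not isolated)
Conditions: 10, n-BuLi, THF, −78 °C; ZnCl2, −78 °C to rt; then 12, Pd2(dba)3 (2 mol %), SPhos (8 mol %), THF, 60 °C
Reagents that add atoms: none
Why: Iodine–lithium exchange, transmetalation to zinc and Negishi coupling with a bulky dialkylbiarylphosphine is a proven way to tri-ortho-substituted biaryls, and the arylzinc reagent tolerates the aldehyde and does not protodemetalate as a 2,6-dialkoxyarylboronic acid would.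

Step 9
Reactants: 15 4,5-bis(benzyloxy)-2-[2,6-bis(benzyloxy)-4-(methoxymethoxy)phenyl]benzaldehyde
Product: 16 1,2-bis(benzyloxy)-4-[2,6-bis(benzyloxy)-4-(methoxymethoxy)phenyl]-5-(2,2-dibromoethenyl)benzene
Conditions: CBr4, PPh3, Et3N, CH2Cl2, 0 °C
Reagents that add atoms: carbon tetrabromide, BrC(Br)(Br)Br
Why: This is the first stage of the Corey–Fuchs homologation (Wittig-type dibromoolefination), with triethylamine keeping the medium non-acidic for the MOM acetal.

Step 10
Reactants: 16 1,2-bis(benzyloxy)-4-[2,6-bis(benzyloxy)-4-(methoxymethoxy)phenyl]-5-(2,2-dibromoethenyl)benzene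
Product: 19 3-{4,5-bis(benzyloxy)-2-[2,6-bis(benzyloxy)-4-(methoxymethoxy)phenyl]phenyl}prop-2-ynoic acid, via lithium acetylide 17 (not isolated), via lithium propiolate 18 (not isolated)
Conditions: n-BuLi (2.3 equiv), THF, −78 °C; CO2, −78 to 0 °C; cold 1 M HCl to pH 3
Reagents that add atoms: carbon dioxide, O=C=O
Why: In the second stage of the Corey–Fuchs sequence, bromine–lithium exchange and Fritsch–Buttenberg–Wiechell-type loss of LiBr give acetylide 17, which is carboxylated in the same flask; the brief cold acidification spares the MOM group.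

Step 11
Reactants: 19 3-{4,5-bis(benzyloxy)-2-[2,6-bis(benzyloxy)-4-(methoxymethoxy)phenyl]phenyl}prop-2-ynoic acid; 6 3,5-bis(benzyloxy)-2-(trimethylsilyl)phenyl trifluoromethanesulfonate
Product: 24 1-[2,4-bis(benzyloxy)-6-hydroxyphenyl]-3-{4,5-bis(benzyloxy)-2-[2,6-bis(benzyloxy)-4-(methoxymethoxy)phenyl]phenyl}prop-2-yn-1-one, via caesium propiolate 20 (not isolated), via aryne 21 (not isolated), via arylcaesium ester 22 (not isolated), via caesium phenolate 23 (not isolated)
Conditions: 19, Cs2CO3 (0.5 equiv), MeOH, rt, evaporate, toluene azeotrope; CsF (3 equiv), 18-crown-6, THF, 40 °C, 6 (1.2 equiv) by syringe pump; AcOH, 0 °C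
Reagents that add atoms: none
Why: Fluoride attacks silicon in 6 and triflate leaves to give aryne 21, carboxylate 20 adds to it, and aryl anion 22 attacks its own ester carbonyl through a four-membered transition state, so the acyl group moves from O to C and phenolate 23 results. The closest known reaction type is the fluoride-induced insertion of arynes into the C–O bond of carboxylic acids, which has been run with arylpropiolic acids, and the acyl shift itself is an anionic Fries-type 1,3-migration. The step needs regioselective addition to an unsymmetrical aryne: the 3-benzyloxy group polarises and distorts the triple bond, so the nucleophile attacks the distal carbon (future C8a) and the charge builds up next to the alkoxy group (future C4a), which gives the 2,4-bis(benzyloxy)-6-hydroxy pattern. It also needs the acyl shift to outrun protonation of 22, which is why the acid enters as its dried caesium salt in THF with no acidic hydrogen in the flask. No ring is closed and no stereocentre is formed, because attack of phenolate 23 on the ynone cannot become productive without a proton, so the chain stays open until the cold acetic acid quench. Slow addition of 6 keeps the aryne concentration low, so that carboxylate 20 and not the hindered, chelated phenolate 23 should capture it.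

Step 12
Reactants: 24 1-[2,4-bis(benzyloxy)-6-hydroxyphenyl]-3-{4,5-bis(benzyloxy)-2-[2,6-bis(benzyloxy)-4-(methoxymethoxy)phenyl]phenyl}prop-2-yn-1-one
Product: 26 5,7-bis(benzyloxy)-2-{4,5-bis(benzyloxy)-2-[2,6-bis(benzyloxy)-4-(methoxymethoxy)phenyl]phenyl}-4H-chromen-4-one, via diethylamino enone 25 (not isolated)
Conditions: Et2NH (5 equiv), DMF, 60 °C
Reagents that add atoms: none
Why: Aza-Michael addition of diethylamine to the ynone gives 25, whose phenol displaces the amine by addition–elimination, which enforces the six-membered pyranone (formal 6-endo closure) and avoids the 5-exo aurone path.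

Step 13
Reactants: 26 5,7-bis(benzyloxy)-2-{4,5-bis(benzyloxy)-2-[2,6-bis(benzyloxy)-4-(methoxymethoxy)phenyl]phenyl}-4H-chromen-4-one
Product: 27 5,7-bis(benzyloxy)-2-{4,5-bis(benzyloxy)-2-[2,6-bis(benzyloxy)-4-hydroxyphenyl]phenyl}-4H-chromen-4-one
Conditions: HCl (cat.), MeOH–THF, 45 °C
Reagents that add atoms: none
Why: Acid-catalysed acetal exchange removes the single MOM group while aryl benzyl ethers and the flavone are inert, so exactly the hydroxyl para to the biaryl bond is freed without any selective reprotection.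

Step 14
Reactants: 27 5,7-bis(benzyloxy)-2-{4,5-bis(benzyloxy)-2-[2,6-bis(benzyloxy)-4-hydroxyphenyl]phenyl}-4H-chromen-4-one
Product: 28 5,7-bis(benzyloxy)-2-{4,5-bis(benzyloxy)-2-[2,6-bis(benzyloxy)-4-hydroxy-3-iodophenyl]phenyl}-4H-chromen-4-one
Conditions: NIS (1.0 equiv), CH2Cl2, −20 to 0 °C, dark
Reagents that add atoms: N-iodosuccinimide, O=C1CCC(=O)N1I
Why: Electrophilic iodination should pick the free-phenol ring, the only ring with three donor oxygens and no acceptor; its two open positions are equivalent and ortho to the hydroxyl, and one equivalent of reagent at low temperature limits double iodination.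

Step 15
Reactants: 28 5,7-bis(benzyloxy)-2-{4,5-bis(benzyloxy)-2-[2,6-bis(benzyloxy)-4-hydroxy-3-iodophenyl]phenyl}-4H-chromen-4-one
Product: 30 2-{2-[3-acetyl-2,6-bis(benzyloxy)-4-hydroxyphenyl]-4,5-bis(benzyloxy)phenyl}-5,7-bis(benzyloxy)-4H-chromen-4-one, via enol ether 29 (not isolated)
Conditions: tributyl(1-ethoxyvinyl)stannane, PdCl2(PPh3)2 (5 mol %), toluene, 100 °C; then 1 M HCl, THF, rt
Reagents that add atoms: tributyl(1-ethoxyvinyl)stannane, CCCC[Sn](CCCC)(CCCC)C(=C)OCC; water, O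
Why: Stille coupling with an acetyl-anion equivalent and mild hydrolysis of enol ether 29 installs the acetyl group without the Lewis acid that a Friedel–Crafts or Fries acylation would need and that would endanger the benzyl ethers.

Step 16
Reactants: 30 2-{2-[3-acetyl-2,6-bis(benzyloxy)-4-hydroxyphenyl]-4,5-bis(benzyloxy)phenyl}-5,7-bis(benzyloxy)-4H-chromen-4-one
Product: 32 5,7-bis(benzyloxy)-6-{4,5-bis(benzyloxy)-2-[5,7-bis(benzyloxy)-4-oxo-4H-chromen-2-yl]phenyl}-4H-chromen-4-one, via dimethylamino enone 31 (not isolated)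
Conditions: Me2NCH(OMe)2, toluene, 100 °C; concentrate; then 1 M HCl, CH2Cl2–THF, 40 °C
Reagents that add atoms: N,N-dimethylformamide dimethyl acetal, COC(OC)N(C)C
Why: In this standard enaminone chromone synthesis the methyl ketone condenses with the amide acetal to 31 and the ortho-hydroxyl displaces dimethylamine under acid; only the para oxygen is free, so only the 6-aryl chromone and not its 8-aryl isomer can form.

Step 17
Reactants: 32 5,7-bis(benzyloxy)-6-{4,5-bis(benzyloxy)-2-[5,7-bis(benzyloxy)-4-oxo-4H-chromen-2-yl]phenyl}-4H-chromen-4-one; 33 4-(benzyloxy)phenylboronic acid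
Product: 34 (2R)-5,7-bis(benzyloxy)-2-[4-(benzyloxy)phenyl]-6-{4,5-bis(benzyloxy)-2-[5,7-bis(benzyloxy)-4-oxo-4H-chromen-2-yl]phenyl}-2,3-dihydro-4H-chromen-4-one
Conditions: 33 (2 equiv), Pd(OCOCF3)2 (10 mol %), (S)-4-tert-butyl-2-(pyridin-2-yl)-4,5-dihydrooxazole (12 mol %), NH4PF6 (30 mol %), H2O (5 equiv), ClCH2CH2Cl, 60 °C
Reagents that add atoms: none
Why: In this palladium-catalysed asymmetric conjugate addition of an arylboronic acid to a chromone, a cationic divalent arylpalladium–pyridine-oxazoline complex inserts C2=C3 and the palladium enolate is protonated; the tert-butyl group of the (S)-ligand blocks one enone face in the same sense as with cyclic enones, which places the aryl group so that C2 should be R (the mirror-image ligand is equally available), while the fully substituted, hindered C2 of the flavone stays inert.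

Step 18
Reactants: 34 (2R)-5,7-bis(benzyloxy)-2-[4-(benzyloxy)phenyl]-6-{4,5-bis(benzyloxy)-2-[5,7-bis(benzyloxy)-4-oxo-4H-chromen-2-yl]phenyl}-2,3-dihydro-4H-chromen-4-one
Product: 35 (2R)-6-[2-(5,7-dihydroxy-4-oxo-4H-chromen-2-yl)-4,5-dihydroxyphenyl]-5,7-dihydroxy-2-(4-hydroxyphenyl)-2,3-dihydro-4H-chromen-4-one
Conditions: H2 (1 atm), 10% Pd/C, THF–MeOH, rt
Reagents that add atoms: none
Why: Catalytic hydrogenolysis removes all seven benzyl ethers under neutral conditions that normally leave flavone and flavanone cores untouched, and the absence of base or strong acid prevents ring opening to the chalcone, which would racemise C2 and scramble the 6-aryl and 8-aryl isomers.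

Compound list
1 | 3,5-bis(benzyloxy)phenol | Oc1cc(OCc2ccccc2)cc(OCc2ccccc2)c1 | starting material
2 | 3,5-bis(benzyloxy)-2-bromophenol | Oc1cc(OCc2ccccc2)cc(OCc2ccccc2)c1Br | intermediate
3 | [3,5-bis(benzyloxy)-2-bromophenoxy]trimethylsilane | C[Si](C)(C)Oc1cc(OCc2ccccc2)cc(OCc2ccccc2)c1Br | intermediate
4 | [2,4-bis(benzyloxy)-6-(trimethylsilyloxy)phenyl]lithium | C[Si](C)(C)Oc1cc(OCc2ccccc2)cc(OCc2ccccc2)c1[Li] | intermediate
5 | lithium 3,5-bis(benzyloxy)-2-(trimethylsilyl)phenolate | [Li+].[O-]c1cc(OCc2ccccc2)cc(OCc2ccccc2)c1[Si](C)(C)C | intermediate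
6 | 3,5-bis(benzyloxy)-2-(trimethylsilyl)phenyl trifluoromethanesulfonate | C[Si](C)(C)c1c(OS(=O)(=O)C(F)(F)F)cc(OCc2ccccc2)cc1OCc1ccccc1 | intermediate
7 | phloroglucinol | Oc1cc(O)cc(O)c1 | starting material
8 | 5-(methoxymethoxy)benzene-1,3-diol | COCOc1cc(O)cc(O)c1 | intermediate
9 | 2-iodo-5-(methoxymethoxy)benzene-1,3-diol | COCOc1cc(O)c(I)c(O)c1 | intermediate
10 | 1,3-bis(benzyloxy)-2-iodo-5-(methoxymethoxy)benzene | COCOc1cc(OCc2ccccc2)c(I)c(OCc2ccccc2)c1 | intermediate
11 | 3,4-bis(benzyloxy)benzaldehyde | O=Cc1ccc(OCc2ccccc2)c(OCc2ccccc2)c1 | starting material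
12 | 4,5-bis(benzyloxy)-2-bromobenzaldehyde | O=Cc1cc(OCc2ccccc2)c(OCc2ccccc2)cc1Br | intermediate
13 | [2,6-bis(benzyloxy)-4-(methoxymethoxy)phenyl]lithium | COCOc1cc(OCc2ccccc2)c([Li])c(OCc2ccccc2)c1 | intermediate
14 | [2,6-bis(benzyloxy)-4-(methoxymethoxy)phenyl]zinc chloride | COCOc1cc(OCc2ccccc2)c([Zn]Cl)c(OCc2ccccc2)c1 | intermediate
15 | 4,5-bis(benzyloxy)-2-[2,6-bis(benzyloxy)-4-(methoxymethoxy)phenyl]benzaldehyde | O=Cc1cc(OCc2ccccc2)c(OCc2ccccc2)cc1-c1c(OCc2ccccc2)cc(OCOC)cc1OCc1ccccc1 | intermediate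
16 | 1,2-bis(benzyloxy)-4-[2,6-bis(benzyloxy)-4-(methoxymethoxy)phenyl]-5-(2,2-dibromoethenyl)benzene | BrC(Br)=Cc1cc(OCc2ccccc2)c(OCc2ccccc2)cc1-c1c(OCc2ccccc2)cc(OCOC)cc1OCc1ccccc1 | intermediate
17 | lithium acetylide of the biaryl ({4,5-bis(benzyloxy)-2-[2,6-bis(benzyloxy)-4-(methoxymethoxy)phenyl]phenyl}ethynyllithium) | [Li]C#Cc1cc(OCc2ccccc2)c(OCc2ccccc2)cc1-c1c(OCc2ccccc2)cc(OCOC)cc1OCc1ccccc1 | intermediate
18 | lithium salt of acid 19 | [Li+].[O-]C(=O)C#Cc1cc(OCc2ccccc2)c(OCc2ccccc2)cc1-c1c(OCc2ccccc2)cc(OCOC)cc1OCc1ccccc1 | intermediate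
19 | 3-{4,5-bis(benzyloxy)-2-[2,6-bis(benzyloxy)-4-(methoxymethoxy)phenyl]phenyl}prop-2-ynoic acid | OC(=O)C#Cc1cc(OCc2ccccc2)c(OCc2ccccc2)cc1-c1c(OCc2ccccc2)cc(OCOC)cc1OCc1ccccc1 | intermediate
20 | caesium salt of acid 19 | [Cs+].[O-]C(=O)C#Cc1cc(OCc2ccccc2)c(OCc2ccccc2)cc1-c1c(OCc2ccccc2)cc(OCOC)cc1OCc1ccccc1 | intermediate
21 | 3,5-bis(benzyloxy)benzyne (1,2-didehydro-3,5-bis(benzyloxy)benzene) | C1#CC(OCc2ccccc2)=CC(OCc2ccccc2)=C1 | intermediate
22 | {2,4-bis(benzyloxy)-6-[(3-arylprop-2-ynoyl)oxy]phenyl}caesium, aryl = the biaryl unit of 19 | [Cs]c1c(OC(=O)C#Cc2cc(OCc3ccccc3)c(OCc3ccccc3)cc2-c2c(OCc3ccccc3)cc(OCOC)cc2OCc2ccccc2)cc(OCc2ccccc2)cc1OCc1ccccc1 | intermediate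
23 | caesium phenolate of ynone 24 | [Cs+].[O-]c1cc(OCc2ccccc2)cc(OCc2ccccc2)c1C(=O)C#Cc1cc(OCc2ccccc2)c(OCc2ccccc2)cc1-c1c(OCc2ccccc2)cc(OCOC)cc1OCc1ccccc1 | intermediate
24 | 1-[2,4-bis(benzyloxy)-6-hydroxyphenyl]-3-{4,5-bis(benzyloxy)-2-[2,6-bis(benzyloxy)-4-(methoxymethoxy)phenyl]phenyl}prop-2-yn-1-one | O=C(C#Cc1cc(OCc2ccccc2)c(OCc2ccccc2)cc1-c1c(OCc2ccccc2)cc(OCOC)cc1OCc1ccccc1)c1c(O)cc(OCc2ccccc2)cc1OCc1ccccc1 | intermediate
25 | 3-(diethylamino) enone from 24 (diethylamine added to the alkyne carbon that bears the biaryl; alkene geometry not fixed) | CCN(CC)C(=CC(=O)c1c(O)cc(OCc2ccccc2)cc1OCc1ccccc1)c1cc(OCc2ccccc2)c(OCc2ccccc2)cc1-c1c(OCc2ccccc2)cc(OCOC)cc1OCc1ccccc1 | intermediate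
26 | 5,7-bis(benzyloxy)-2-{4,5-bis(benzyloxy)-2-[2,6-bis(benzyloxy)-4-(methoxymethoxy)phenyl]phenyl}-4H-chromen-4-one | O=c1cc(-c2cc(OCc3ccccc3)c(OCc3ccccc3)cc2-c2c(OCc3ccccc3)cc(OCOC)cc2OCc2ccccc2)oc2cc(OCc3ccccc3)cc(OCc3ccccc3)c12 | intermediate
27 | 5,7-bis(benzyloxy)-2-{4,5-bis(benzyloxy)-2-[2,6-bis(benzyloxy)-4-hydroxyphenyl]phenyl}-4H-chromen-4-one | O=c1cc(-c2cc(OCc3ccccc3)c(OCc3ccccc3)cc2-c2c(OCc3ccccc3)cc(O)cc2OCc2ccccc2)oc2cc(OCc3ccccc3)cc(OCc3ccccc3)c12 | intermediate
28 | 5,7-bis(benzyloxy)-2-{4,5-bis(benzyloxy)-2-[2,6-bis(benzyloxy)-4-hydroxy-3-iodophenyl]phenyl}-4H-chromen-4-one | O=c1cc(-c2cc(OCc3ccccc3)c(OCc3ccccc3)cc2-c2c(OCc3ccccc3)cc(O)c(I)c2OCc2ccccc2)oc2cc(OCc3ccccc3)cc(OCc3ccccc3)c12 | intermediate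
29 | 5,7-bis(benzyloxy)-2-{4,5-bis(benzyloxy)-2-[2,6-bis(benzyloxy)-3-(1-ethoxyethenyl)-4-hydroxyphenyl]phenyl}-4H-chromen-4-one | O=c1cc(-c2cc(OCc3ccccc3)c(OCc3ccccc3)cc2-c2c(OCc3ccccc3)cc(O)c(C(=C)OCC)c2OCc2ccccc2)oc2cc(OCc3ccccc3)cc(OCc3ccccc3)c12 | intermediate
30 | 2-{2-[3-acetyl-2,6-bis(benzyloxy)-4-hydroxyphenyl]-4,5-bis(benzyloxy)phenyl}-5,7-bis(benzyloxy)-4H-chromen-4-one | O=c1cc(-c2cc(OCc3ccccc3)c(OCc3ccccc3)cc2-c2c(OCc3ccccc3)cc(O)c(C(C)=O)c2OCc2ccccc2)oc2cc(OCc3ccccc3)cc(OCc3ccccc3)c12 | intermediate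
31 | (E)-3-(dimethylamino)prop-2-enoyl analogue of 30 (acetyl replaced by C(=O)CH=CHNMe2) | O=c1cc(-c2cc(OCc3ccccc3)c(OCc3ccccc3)cc2-c2c(OCc3ccccc3)cc(O)c(C(=O)/C=C/N(C)C)c2OCc2ccccc2)oc2cc(OCc3ccccc3)cc(OCc3ccccc3)c12 | intermediate
32 | 5,7-bis(benzyloxy)-6-{4,5-bis(benzyloxy)-2-[5,7-bis(benzyloxy)-4-oxo-4H-chromen-2-yl]phenyl}-4H-chromen-4-one | O=c1ccoc2cc(OCc3ccccc3)c(-c3cc(OCc4ccccc4)c(OCc4ccccc4)cc3-c3cc(=O)c4c(OCc5ccccc5)cc(OCc5ccccc5)cc4o3)c(OCc3ccccc3)c12 | intermediate
33 | 4-(benzyloxy)phenylboronic acid | OB(O)c1ccc(OCc2ccccc2)cc1 | starting material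
34 | (2R)-5,7-bis(benzyloxy)-2-[4-(benzyloxy)phenyl]-6-{4,5-bis(benzyloxy)-2-[5,7-bis(benzyloxy)-4-oxo-4H-chromen-2-yl]phenyl}-2,3-dihydro-4H-chromen-4-one | O=C1C[C@H](c2ccc(OCc3ccccc3)cc2)Oc2cc(OCc3ccccc3)c(-c3cc(OCc4ccccc4)c(OCc4ccccc4)cc3-c3cc(=O)c4c(OCc5ccccc5)cc(OCc5ccccc5)cc4o3)c(OCc3ccccc3)c21 | intermediate
35 | (2R)-6-[2-(5,7-dihydroxy-4-oxo-4H-chromen-2-yl)-4,5-dihydroxyphenyl]-5,7-dihydroxy-2-(4-hydroxyphenyl)-2,3-dihydro-4H-chromen-4-one | O=C1C[C@H](c2ccc(O)cc2)Oc2cc(O)c(-c3cc(O)c(O)cc3-c3cc(=O)c4c(O)cc(O)cc4o3)c(O)c21 | target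

Total step count: 18. Longest linear sequence: 14 steps (steps 4, 5, 6, 8 and then 9 to 18, from phloroglucinol).

Steps most likely to fail

Step 11 (aryne insertion). Three processes threaten it: protonation of the aryl anion before the acyl shift, further arylation of the product phenolate by surplus aryne, and loss of CO2 from the propiolate.
- The fallback gives up the aryne and builds the flavone by the Baker–Venkataraman route. It sets out from aldehyde 15 and comes back at phenol 27.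
- Pinnick oxidation (NaClO2, NaH2PO4, 2-methylbut-2-ene) should give 4,5-bis(benzyloxy)-2-[2,6-bis(benzyloxy)-4-(methoxymethoxy)phenyl]benzoic acid F1.
- Carbodiimide/DMAP esterification with commercial 1-[2,4-bis(benzyloxy)-6-hydroxyphenyl]ethan-1-one should give 2-acetyl-3,5-bis(benzyloxy)phenyl 4,5-bis(benzyloxy)-2-[2,6-bis(benzyloxy)-4-(methoxymethoxy)phenyl]benzoate F2.
- KOH in pyridine should move the aroyl group to carbon and give 1-[2,4-bis(benzyloxy)-6-hydroxyphenyl]-3-{4,5-bis(benzyloxy)-2-[2,6-bis(benzyloxy)-4-(methoxymethoxy)phenyl]phenyl}propane-1,3-dione F3.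
- HCl in MeOH–THF at reflux should cyclodehydrate the diketone and remove the MOM group in one operation, which gives 27.

Step 17 (asymmetric conjugate arylation). The risks are sluggish insertion of the electron-rich, hindered chromone, competing protodeboronation, and poor facial selectivity.
- The fallback makes the flavanone through the chalcone and separates the enantiomers. It sets out from acetophenone 30 and comes back at 34.
- Claisen–Schmidt condensation with 4-(benzyloxy)benzaldehyde (KOH, EtOH–THF, rt) should give the (E)-2'-hydroxychalcone F4.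
- NaOAc in refluxing ethanol should close it by oxa-Michael addition to the racemic flavanone F5.
- Preparative chromatography on a polysaccharide-type chiral phase should deliver 34.
- The (2S)-enantiomer F6 can be returned to the chalcone–flavanone equilibrium with base and recycled.

Step 18 (global hydrogenolysis). The risks are over-reduction (cleavage of the benzylic C2–O1 bond, reduction of a carbonyl group or of the flavone C2=C3 bond) and stalling because partly deprotected material precipitates on the catalyst.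
- The fallback replaces reduction by Lewis-acid debenzylation with a cation scavenger: BCl3 and pentamethylbenzene in CH2Cl2 at −78 °C, followed by a methanol quench.
- It sets out from 34 and comes back directly at 35. It makes no new compound (F0).

Further compounds
F1 | step 11 | 4,5-bis(benzyloxy)-2-[2,6-bis(benzyloxy)-4-(methoxymethoxy)phenyl]benzoic acid | OC(=O)c1cc(OCc2ccccc2)c(OCc2ccccc2)cc1-c1c(OCc2ccccc2)cc(OCOC)cc1OCc1ccccc1
F2 | step 11 | 2-acetyl-3,5-bis(benzyloxy)phenyl 4,5-bis(benzyloxy)-2-[2,6-bis(benzyloxy)-4-(methoxymethoxy)phenyl]benzoate | CC(=O)c1c(OC(=O)c2cc(OCc3ccccc3)c(OCc3ccccc3)cc2-c2c(OCc3ccccc3)cc(OCOC)cc2OCc2ccccc2)cc(OCc2ccccc2)cc1OCc1ccccc1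
F3 | step 11 | 1-[2,4-bis(benzyloxy)-6-hydroxyphenyl]-3-{4,5-bis(benzyloxy)-2-[2,6-bis(benzyloxy)-4-(methoxymethoxy)phenyl]phenyl}propane-1,3-dione | O=C(CC(=O)c1c(O)cc(OCc2ccccc2)cc1OCc1ccccc1)c1cc(OCc2ccccc2)c(OCc2ccccc2)cc1-c1c(OCc2ccccc2)cc(OCOC)cc1OCc1ccccc1
F4 | step 17 | (E)-2'-hydroxychalcone from 30 and 4-(benzyloxy)benzaldehyde | O=C(/C=C/c1ccc(OCc2ccccc2)cc1)c1c(O)cc(OCc2ccccc2)c(-c2cc(OCc3ccccc3)c(OCc3ccccc3)cc2-c2cc(=O)c3c(OCc4ccccc4)cc(OCc4ccccc4)cc3o2)c1OCc1ccccc1
F5 | step 17 | racemic flavanone (racemate of 34) | O=C1CC(c2ccc(OCc3ccccc3)cc2)Oc2cc(OCc3ccccc3)c(-c3cc(OCc4ccccc4)c(OCc4ccccc4)cc3-c3cc(=O)c4c(OCc5ccccc5)cc(OCc5ccccc5)cc4o3)c(OCc3ccccc3)c21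
F6 | step 17 | (2S)-enantiomer of 34 | O=C1C[C@@H](c2ccc(OCc3ccccc3)cc2)Oc2cc(OCc3ccccc3)c(-c3cc(OCc4ccccc4)c(OCc4ccccc4)cc3-c3cc(=O)c4c(OCc5ccccc5)cc(OCc5ccccc5)cc4o3)c(OCc3ccccc3)c21
F0 | step 18 | none | none
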